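The catalyst is single-handed, so each flask is a race between two mirror images, and the south-west run shows how that race goes.

| flask | left-handed substrate | right-handed substrate | solid reagent | catalyst | remark | time |
|---|---|---|---|---|---|---|
| south-west | 0.15 M | 0.15 M | 3 equiv | 0.1 mol% | run made earlier |  |
| alder | 0.10 M | 0.10 M | 3.00 equiv | 0.1 mol% |  | 3.0 min |
| larch | 0.10 M | 0.10 M | 3.00 equiv | 0.03 mol% |  | 3.0 min |
- south-west (time / s: right-handed substrate / %, left-handed substrate / %, left-handed product / %): 15.0: 43.1, 40.7, 10.2; 40.0: 32.3, 23.9, 25.9; 80.0: 21.6, 11.3, 39.9; 120: 13.0, 4.4, 45.1

(each reading ± 1 percentage point)
- catalyst is single-handed; left-handed substrate and right-handed substrate are mirror images of each other, charged as a racemate, each of them at the stated concentration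
- given per volume of solution although it is solid: solid reagent
- at the start none of the solid reagent is in solution
- an excess is the difference of the two amounts in percent of their sum
- an excess is below zero if the other one leads
- no earlier run changes the charge of catalyst; that part of a forecast is a guess
- the flask that ends with the higher excess of right-handed substrate over left-handed substrate among what is left of the two, or "neither" when 2 percentage points or less lies between them (alder / larch / neither)
- excess of right-handed substrate over left-handed substrate among what is left of the two at the end, alder
- excess of right-handed substrate over left-handed substrate among what is left of the two at the end, larch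

I let f be the fraction of its own charge that a substrate still has, and at the last south-west reading I get

s = ln f(left) / ln f(right) = 1.80

This s, the selectivity factor, reads 1.77 at 80.0 s too. I therefore take f(left) = f(right)^s, and the excess follows from how far the left-handed substrate has gone. I measure that distance as a dose: running time times c(catalyst), expressed in south-west seconds. I reckon it for two extreme versions of each flask.

Reagent never fails: alder 120 s, excess near 49.4%; larch 36.0 s, excess near 14.9%.

Reagent fails early: I suppose that the south-west stock of 0.450 M was just used up at 120 s, that each new flask drains at the same pace and that the race stops when its stock ends, so the 0.300 M in each new flask lasts 80.0 s. Alder then gets 53.3 s, between the readings with excesses 14.9% and 31.3%; larch gets 16.0 s, near 2.86%.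

I expect the real flasks to lie between these extremes, and since alder's dose is 3.33 times larch's at either extreme, I choose alder. The forecast, reasoning “With excess reagent, I take rate as proportional to actual catalyst concentration”, names alder, with 47% (37% to 64%) and 15% (9% to 24%); my reckoning gives ranges, not its numbers.

The flask gives alder, with 35.7% against 13.6%.

    2 partner → self-condensation product (k = 0.120 M⁻¹ s⁻¹)
    partner + catalyst + right-handed substrate → catalyst + right-handed product (k = 1200 M⁻² s⁻¹)
    partner + catalyst + left-handed substrate → catalyst + left-handed product (k = 2000 M⁻² s⁻¹)
    partner → decomposition product (k = 8.10 × 10⁻⁵ s⁻¹)
    solid reagent ⇌ partner, rate k5*(cs5 - [partner]) while solid is left; crystals form when [partner] > cs5 (solubility = 0.0690 M, k = 0.500 s⁻¹)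

The forecast for alder stands 11 percentage points high; alder's solid reagent is 10.1% of its charge at 1.50 min and 0% at 3.00 min. With s, alder's 15% of left-handed substrate implies 35.6% of right-handed, against 33% simulated. A neighbouring flask, alder with 1.20 equiv of solid reagent and its other charges and time unchanged, ends with 0% of that reagent and 50% of its left-handed substrate, which implies 68.0% of right-handed and an excess of 15.3%; that flask holds 66% and gives 13.8%.

The earlier runs and the new flask were generated by integration from invented constants; noise was put on by code.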